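You can start from the easiest ratio on the card, coupling partner over starting material, since one coupling partner is consumed per starting material turned over.

| flask | starting material | coupling partner | free catalyst | remark | time |
|---|---|---|---|---|---|
| Monday's | 0.081 M | 0.0946 M | 2.6 mM | run made earlier |  |
| Sunday's | 0.38 M | 0.0946 M | 2.6 mM | run made earlier |  |
| Tuesday's | 0.086 M | 0.0946 M | 1.9 mM | run made earlier |  |
| green | 0.086 M | 0.0946 M | 2.6 mM |  | 8.0 min |
| red | 0.086 M | 0.0500 M | 8.0 mM |  | 8.0 min |
| amber | 0.060 M | 0.0946 M | 2.6 mM |  | 8.0 min |
| grey | 0.060 M | 0.400 M | 4.0 mM |  | 8.0 min |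
| blue | 0.086 M | 0.0300 M | 0.80 mM |  | 8.0 min |
| violet | 0.25 M | 0.0946 M | 2.6 mM |  | 8.0 min |

| run | time / min | target / % | starting material / % |
|---|---|---|---|
| Monday's | 0.833 | 20.8 | 79.8 |
| Monday's | 1.50 | 33.7 | 65.3 |
| Monday's | 2.50 | 48.5 | 50.9 |
| Monday's | 3.00 | 53.5 | 44.9 |
| Monday's | 4.00 | 64.1 | 35.3 |
| Sunday's | 0.333 | 3.2 | 96.0 |
| Sunday's | 1.00 | 9.5 | 89.5 |
| Sunday's | 2.00 | 15.0 | 84.5 |
| Sunday's | 3.00 | 20.6 | 78.7 |
| Sunday's | 4.00 | 22.5 | 75.0 |
| Tuesday's | 0.333 | 6.1 | 92.5 |
| Tuesday's | 0.667 | 12.4 | 86.7 |
| Tuesday's | 1.00 | 17.7 | 81.6 |
| Tuesday's | 2.00 | 32.2 | 66.7 |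
| Tuesday's | 4.00 | 52.1 | 46.4 |

(scatter of a reading: 0.5 percentage points)

* the flasks by amount of target, in percent of the starting material charged, highest first, at 8.0 min (green / red / amber / grey / blue / violet)
* the same order at 25 s (green / red / amber / grey / blue / violet)
* the amount of target, in percent of the starting material charged of the flask you put first, at 8.0 min
* the amount of target, in percent of the starting material charged of the flask you put last, at 8.0 min

Sunday's flask shows this directly: by 4.00 min it had consumed 0.0950 M of starting material, about equal to the 0.0946 M of coupling partner charged. So wherever the coupling partner is the limiting reagent, that ratio caps the conversion: 58.1% in red, 34.9% in blue and 37.8% in violet.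

When does each flask reach its cap? Monday's first reading gives a turnover n of 7.78 min⁻¹ per catalyst, so the partner charge lasts about τ, the charge divided by n times the catalyst: 0.803 min in red, 4.82 min in blue and 4.68 min in violet, each shorter than the 8.0 min allowed.

What does the time after τ cost? Sunday's missing balance rose from 0.7 percentage points at 3.00 min to 2.5 points at 4.00 min, as its partner charge was used up. I take that as a rough leak s, the share of target lost from the balance per minute at 2.6 mM of catalyst: 0.0800 min⁻¹, a reading from four values that each scatter by 0.5 points, and since the missing balance can hold catalyst-bound forms as well as isomer, I set no bound on its error.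

Work in logarithms: while the way back from isomer stays small, ln(cap/target) = x = s × (catalyst/2.6 mM) × (time after τ), an estimate with no floor, although that step stands as reversible on the card and these runs give no equilibrium constant for it. That gives 1.77 for red, 0.266 for violet and 0.0783 for blue, so my reckoning, with no way back counted, puts target at 9.89%, 29.0% and 32.3%, with red last.

The forecast differs: grey > amber > green > red > violet > blue at 8.0 min, red > grey > amber > green > violet > blue at 25 s, top 96% (91% to 99%), low 28% (23% to 32%) for blue, with red about 33, on the grounds that “Once partner is gone, free catalyst isomerises target.”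

The flasks give grey > amber > green > blue > violet > red at 8.0 min and red > grey > amber > green > violet > blue at 25 s, with top 97.6% and low 14.8%.

    target + free catalyst ⇌ isomer of the product + free catalyst, rate k1*[free catalyst]*[target] forward; the back reaction follows from the equilibrium constant (K = 2.80, k = 2.10 L mol⁻¹ s⁻¹)
    catalyst intermediate C ⇌ free catalyst + target (K = 0.130 M, k = 0.400 s⁻¹)
    starting material + catalyst intermediate A ⇌ catalyst intermediate B (K = 14.0 L mol⁻¹, k = 3.40 L mol⁻¹ s⁻¹)
    coupling partner + free catalyst → catalyst intermediate A (k = 220 L mol⁻¹ s⁻¹)
    catalyst intermediate B ⇌ released group + catalyst intermediate C (K = 0.0550 M, k = 23.0 s⁻¹)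

Red, at 14.8%, stands below the forecast's 33 and above my 9.89%, with isomer over target at 2.77 beside the equilibrium constant K1 of 2.8, and with 14.7% of target still there at 80.0 min, so x has to stop at ln(1 + K1), which is 1.34, and target at a floor of cap/(1 + K1). Take its neighbour with 0.013 M of coupling partner: the cap is 15.1%, τ is 0.209 min, and x is 1.92, past that stop, so the mended reckoning gives the floor, 3.97% of target. That flask holds 84.9% of starting material, 10.9% of isomer and 3.89% of target.

The numbers in the tables come from a simulation from invented constants.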